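Monday's run is the very flask I am asked about, followed through its first minutes, so I read its early readings forward.

| setting | Monday's | flask |
|---|---|---|
| substrate | 0.39 M | 0.39 M |
| reagent in the second phase | 0.507 M | 0.507 M |
| protic impurity | 7.8 mM | 7.80 mM |
| remark | the very flask that is asked about, followed so far |  |
| time |  | 25 min |
| volume of the second phase over the first |  | 0.50 |

- Monday's (time / min: target / %, substrate / %): 0.250: 0.3, 99.6; 0.833: 1.9, 99.1; 1.33: 3.1, 97.3; 2.00: 5.8, 93.7; 3.00: 8.0, 90.3; 4.00: 10.9, 84.5; 5.00: 12.4, 81.7

(each reading ± 0.5 percentage points)

- in the second phase: reagent in the second phase; everything else is in the first
- charges count per volume of the first phase; a concentration in a rate is the amount of a species over the volume of its own phase; every rate counts per litre of the first phase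
- the earlier runs hold the two phases in the same ratio of volumes as the flask asked about

1. target at 25 min, in percent of the substrate charged
2. part of the substrate charged that has reacted at 25 min

Let x and p be the fractions of the substrate charged that stand as substrate and as target. Suppose substrate makes target and target is lost, each in a step first order in its own species and in the same reagent. Then the reagent and the clock cancel from the ratio of rates: dp/dx = s p/x − 1, so p = (x^s − x)/(1 − s). Monday's last reading, 12.4 % target at 81.7 % substrate, put into that curve gives s = 3.98, the selectivity factor: the rate constant for losing target over that for making it. It is a reading and carries the scatter of the readings.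

Now the run in slow motion. At first the protic impurity stands at hardly any of the substrate charge, and on this curve the loss of target over its making is s p/x, which Monday's reading at 0.833 min puts at 7.64 % and Monday's last reading at 60.4 %. The two rates meet at x = 62.9 %, where p = 15.8 %, the ceiling of this curve; beyond it target falls while substrate still goes. How fast x travels depends on the reagent, of which 1.30 equivalents are charged, and I read that less well, so I set no figure of my own on the part reacted. My own estimate for target at the asked time is below 15.8 %, a number that carries the scatter of s.

The forecast gives 23 % target and 68 % reacted, on the ground that “the side loss needs both target and substrate”; its target stands above my ceiling.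

The flask gives 14.4 % target and 52.2 % reacted.

    reagent in the reaction phase ⇌ reagent in the second phase, rate k1*([reagent in the reaction phase] - [reagent in the second phase]/K1) per volume of the first phase (partition coefficient = 9.50, kL = 0.00880 s⁻¹)
    reagent in the reaction phase ⇌ dormant form (K = 0.510, k = 5.50 × 10⁻⁴ s⁻¹)
    reagent in the reaction phase + target → over-reacted product (k = 0.0750 L mol⁻¹ s⁻¹)
    substrate + reagent in the reaction phase → target (k = 0.0190 L mol⁻¹ s⁻¹)
    reagent in the reaction phase + protic impurity → quenched reagent (k = 1.20 L mol⁻¹ s⁻¹)

At 47.8 % substrate the curve gives 14.3 % target, beside the flask's 14.4 %. Reagent use by the substrate step over that by the target step goes from 1.3 at 7.50 min to 0.84 at 25.0 min, and target goes from 15.9 % at 12.5 min to 14.4 %.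

The same flask read at 15 min holds 58.9 % substrate, where the curve with s gives 15.7 % target. The computed flask there holds 15.8 %.

Readings and results were computed for an exercise, and the scatter is random.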